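**Plan**

- Retrosynthesis: both hydroxyquinones are unveiled last from methoxyquinones. Ring A is then cut at two bonds, C(=O)–C(bearing ring B) and C(=O)–C(bearing the phenethyl chain). The inter-ring bond is traced back to an aryl–alkyne bond.
- Enabling feature: in ring A the four contiguous carbons C(=O)–C(OH)=C(CH3)–C(=O) are a squaric acid unit (cyclobutenedione 3). The remaining C=C edge, carrying the phenethyl chain and ring B, is a trisubstituted alkene, so ring A = cyclobutenone + alkene by 4π opening and 6π closure.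
- Forward: the two benzene rings are bought. Ring B is built first from 3 and a 2-lithiobut-1-ene by the same ring expansion (steps 2–4) and fixed as its trimethyl ether. Iodination, Sonogashira coupling and syn-hydrozirconation/iodination give vinyl iodide 18; its lithio derivative adds to a second molecule of 3, and ring A is closed last (step 9).
- Finish: one oxidation (quinone A from its hydroquinone, quinone B by oxidative demethylation), then hydrolysis of the two vinylogous methyl esters.
- Stereochemistry: the target has no stereocentre. Only the E geometry of 18 (syn addition of Zr–H) matters; the hindered biquinone axis has no descriptor in the target and is not controlled.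

Key step: step 9

Remarks: Ar = 2,4,5-trimethoxy-6-[2-(2-methoxyphenyl)ethyl]-3-methylphenyl (the protected ring B). Lithium alkoxides present before aqueous work-up are mere protonation states and are not numbered separately.

**Route**

Step 1
Reactants: 1 dimethyl squarate
Product: 3 3-methoxy-4-methylcyclobut-3-ene-1,2-dione, via methyllithium adduct 2 (not isolated)
Conditions: MeLi, THF, −78 °C; 1 M HCl quench; then crude 2, conc. HCl (cat.), CH2Cl2, rt
Reagents that add atoms: methyllithium, C[Li]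
Why: 1,2-addition of methyllithium to one carbonyl of the squarate, then acid-promoted allylic ionisation and loss of methanol from the vinylogous hemiketal, is the standard route to 3-alkoxy-4-alkylcyclobutenediones.

Step 2
Reactants: 4 2-methoxybenzyl chloride; 5 2,3-dibromopropene
Product: 7 2-bromo-4-(2-methoxyphenyl)but-1-ene, via benzylic Grignard reagent 6 (not isolated)
Conditions: Mg, Et2O, 0 °C to rt (slow addition of 4); then 5, 0 °C to rt
Reagents that add atoms: none
Why: Allylic substitution of 2,3-dibromopropene by a benzylic Grignard reagent leaves the vinylic bromide untouched, as in the usual preparation of 2-bromo-4-arylbut-1-enes.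

Step 3
Reactants: 7 2-bromo-4-(2-methoxyphenyl)but-1-ene; 3 3-methoxy-4-methylcyclobut-3-ene-1,2-dione
Product: 9 racemic 4-hydroxy-3-methoxy-4-[4-(2-methoxyphenyl)but-1-en-2-yl]-2-methylcyclobut-2-en-1-one, via vinyllithium 8 (not isolated)
Conditions: t-BuLi (2 equiv), Et2O, −78 °C; then 3, THF, −78 °C; aq. NH4Cl
Reagents that add atoms: none
Why: Bromine–lithium exchange gives the 2-lithioalkene, which adds 1,2 to the more electrophilic carbonyl of 3 (the one next to the methoxy-bearing carbon; the other is a vinylogous ester), and the racemic carbinol centre is lost in step 4.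

Step 4
Reactants: 9 racemic 4-hydroxy-3-methoxy-4-[4-(2-methoxyphenyl)but-1-en-2-yl]-2-methylcyclobut-2-en-1-one
Product: 13 1,3,4-trimethoxy-5-[2-(2-methoxyphenyl)ethyl]-2-methylbenzene, via dienylketene 10 (not isolated), via cyclohexadienone 11 (not isolated), via hydroquinone 12 (not isolated)
Conditions: p-xylene, reflux, Ar; evaporate; then Me2SO4, K2CO3, acetone, reflux, Ar
Reagents that add atoms: dimethyl sulfate, COS(=O)(=O)OC
Why: The thermal cyclobutenone-to-hydroquinone ring expansion (4π opening, 6π electrocyclisation, enolisation) puts the arylethyl chain next to the oxygen flanked by methoxy, and Williamson methylation of the air-sensitive hydroquinone fixes ring B as its trimethyl ether.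

Step 5
Reactants: 13 1,3,4-trimethoxy-5-[2-(2-methoxyphenyl)ethyl]-2-methylbenzene
Product: 14 1-iodo-2,4,5-trimethoxy-6-[2-(2-methoxyphenyl)ethyl]-3-methylbenzene
Conditions: N-iodosuccinimide (1.05 equiv), CF3CO2H (cat.), MeCN, 0 °C to rt, dark
Reagents that add atoms: N-iodosuccinimide, O=C1CCC(=O)N1I
Why: Electrophilic aromatic iodination should go to the only free position of the trimethoxy ring, which is ortho and para to two methoxy groups and far more activated than the mono-methoxy ring.

Step 6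
Reactants: 14 1-iodo-2,4,5-trimethoxy-6-[2-(2-methoxyphenyl)ethyl]-3-methylbenzene; 15 4-phenylbut-1-yne
Product: 16 1,3,4-trimethoxy-5-[2-(2-methoxyphenyl)ethyl]-2-methyl-6-(4-phenylbut-1-yn-1-yl)benzene
Conditions: PdCl2(PPh3)2 (5 mol %), CuI (10 mol %), Et3N, DMF, 70 °C
Reagents that add atoms: none
Why: Sonogashira coupling; the iodide is chosen so that oxidative addition of zerovalent palladium to the hindered, electron-rich ring stays feasible, and this bond becomes the inter-ring bond of the target.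

Step 7
Reactants: 16 1,3,4-trimethoxy-5-[2-(2-methoxyphenyl)ethyl]-2-methyl-6-(4-phenylbut-1-yn-1-yl)benzene
Product: 18 (E)-1-(2-iodo-4-phenylbut-1-en-1-yl)-2,4,5-trimethoxy-6-[2-(2-methoxyphenyl)ethyl]-3-methylbenzene, via vinylzirconocene 17 (not isolated)
Conditions: Cp2Zr(H)Cl (2 equiv), THF, rt to 45 °C; then I2, THF, 0 °C
Reagents that add atoms: iodine, [I][I]
Why: Syn-hydrozirconation should place zirconium on the alkyne carbon remote from the 2,6-disubstituted aryl group (steric control, with excess hydride allowing equilibration), and iodinolysis with retention gives the E iodide with aryl and iodine trans.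

Step 8
Reactants: 18 (E)-1-(2-iodo-4-phenylbut-1-en-1-yl)-2,4,5-trimethoxy-6-[2-(2-methoxyphenyl)ethyl]-3-methylbenzene; 3 3-methoxy-4-methylcyclobut-3-ene-1,2-dione
Product: 20 racemic 4-hydroxy-3-methoxy-2-methyl-4-[(1E)-1-Ar-4-phenylbut-1-en-2-yl]cyclobut-2-en-1-one, via vinyllithium 19 (not isolated)
Conditions: t-BuLi (2 equiv), Et2O, −78 °C; then 3, THF, −78 °C; aq. NH4Cl
Reagents that add atoms: none
Why: Iodine–lithium exchange proceeds with retention of alkene geometry at −78 °C, and the vinyllithium (lithium on the unhindered side, trans to Ar) adds 1,2 to the same carbonyl of 3 as in step 3; the racemic carbinol centre is lost in step 9.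

Step 9
Reactants: 20 racemic 4-hydroxy-3-methoxy-2-methyl-4-[(1E)-1-Ar-4-phenylbut-1-en-2-yl]cyclobut-2-en-1-one
Product: 23 3-methoxy-2-methyl-5-(2-phenylethyl)-6-Ar-benzene-1,4-diol, via dienylketene 21 (not isolated), via cyclohexadienone 22 (not isolated)
Conditions: p-xylene (degassed), reflux, Ar
Reagents that add atoms: none
Why: Heating opens the cyclobutenone by a conrotatory 4π electrocyclic ring opening in which the hydroxyl rotates outward, so the butenyl group points toward the ketene in 21; a thermal disrotatory 6π electrocyclisation then joins the ketene carbon to the alkene carbon that carries ring B, closing ring A as cyclohexadienone 22, which enolises to hydroquinone 23. The closest known reaction type is the thermal ring expansion of squarate-derived 4-alkenyl- and 4-aryl-4-hydroxycyclobutenones to hydroquinones and quinones. Ring A is the only ring formed, and its mode of closure is this 6π electrocyclisation of the ketene–diene system. No stereocentre remains: the sp3 carbon of 22 is lost on aromatisation, and the hindered biaryl axis forms without control, as the target has no descriptor there. The step needs the right torquoselectivity (hydroxyl outward, secured by the donor character of the OH group; otherwise the ketene would lactonise to a butenolide), the right regiochemistry (fixed by the constitution of 20, whose carbinol carbon lies next to the methoxy-bearing carbon), and an accessible closing terminus (secured by the E alkene, which puts hydrogen and not the hexasubstituted aryl group on the inside).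

Step 10
Reactants: 23 3-methoxy-2-methyl-5-(2-phenylethyl)-6-Ar-benzene-1,4-diol
Product: 25 4,4'-dimethoxy-2-[2-(2-methoxyphenyl)ethyl]-5,5'-dimethyl-2'-(2-phenylethyl)-[1,1'-bi(cyclohexane)]-1,1',4,4'-tetraene-3,3',6,6'-tetrone, via ring-A quinone 24 (not isolated)
Conditions: (NH4)2Ce(NO3)6 (5 equiv), MeCN/H2O, 0 °C
Reagents that add atoms: water, O
Why: Tetravalent cerium oxidises the hydroquinone to quinone A at once and then demethylates the para-dimethoxy pair of ring B oxidatively (arene radical cation, attack of water, loss of methanol); the mono-methoxy ring has a higher oxidation potential and should be spared, and the remaining methoxy group of ring B survives as a vinylogous ester.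

Step 11
Reactants: 25 4,4'-dimethoxy-2-[2-(2-methoxyphenyl)ethyl]-5,5'-dimethyl-2'-(2-phenylethyl)-[1,1'-bi(cyclohexane)]-1,1',4,4'-tetraene-3,3',6,6'-tetrone
Product: 26 4,4'-dihydroxy-2-[2-(2-methoxyphenyl)ethyl]-5,5'-dimethyl-2'-(2-phenylethyl)-[1,1'-bi(cyclohexane)]-1,1',4,4'-tetraene-3,3',6,6'-tetrone (target)
Conditions: 2 M NaOH, THF/H2O, rt; then 1 M HCl
Reagents that add atoms: sodium hydroxide, [Na+].[OH-]
Why: Hydroxide displaces methoxide at the two methoxy-bearing quinone carbons by addition–elimination (saponification of vinylogous esters); both quinones are fully substituted, so no conjugate-addition site is open, and acidification returns the two hydroxyquinones while the aryl methyl ether is untouched.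

**Compound list**

1 | dimethyl squarate (3,4-dimethoxycyclobut-3-ene-1,2-dione) | COC1=C(OC)C(=O)C1=O | starting material
2 | racemic 4-hydroxy-2,3-dimethoxy-4-methylcyclobut-2-en-1-one | CC1(O)C(OC)=C(OC)C1=O | intermediate
3 | 3-methoxy-4-methylcyclobut-3-ene-1,2-dione | COC1=C(C)C(=O)C1=O | intermediate
4 | 2-methoxybenzyl chloride | COc1ccccc1CCl | starting material
5 | 2,3-dibromopropene | C=C(Br)CBr | starting material
6 | (2-methoxybenzyl)magnesium chloride | COc1ccccc1C[Mg]Cl | intermediate
7 | 2-bromo-4-(2-methoxyphenyl)but-1-ene | C=C(Br)CCc1ccccc1OC | intermediate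
8 | [4-(2-methoxyphenyl)but-1-en-2-yl]lithium | [Li]C(=C)CCc1ccccc1OC | intermediate
9 | racemic 4-hydroxy-3-methoxy-4-[4-(2-methoxyphenyl)but-1-en-2-yl]-2-methylcyclobut-2-en-1-one | C=C(CCc1ccccc1OC)C1(O)C(OC)=C(C)C1=O | intermediate
10 | (3Z)-4-hydroxy-3-methoxy-7-(2-methoxyphenyl)-2-methyl-5-methylidenehepta-1,3-dien-1-one | O=C=C(C)/C(OC)=C(O)\C(=C)CCc1ccccc1OC | intermediate
11 | 4-hydroxy-3-methoxy-5-[2-(2-methoxyphenyl)ethyl]-2-methylcyclohexa-2,4-dien-1-one | CC1=C(OC)C(O)=C(CCc2ccccc2OC)CC1=O | intermediate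
12 | 3-methoxy-5-[2-(2-methoxyphenyl)ethyl]-2-methylbenzene-1,4-diol | Cc1c(O)cc(CCc2ccccc2OC)c(O)c1OC | intermediate
13 | 1,3,4-trimethoxy-5-[2-(2-methoxyphenyl)ethyl]-2-methylbenzene | Cc1c(OC)cc(CCc2ccccc2OC)c(OC)c1OC | intermediate
14 | 1-iodo-2,4,5-trimethoxy-6-[2-(2-methoxyphenyl)ethyl]-3-methylbenzene | Cc1c(OC)c(I)c(CCc2ccccc2OC)c(OC)c1OC | intermediate
15 | 4-phenylbut-1-yne | C#CCCc1ccccc1 | starting material
16 | 1,3,4-trimethoxy-5-[2-(2-methoxyphenyl)ethyl]-2-methyl-6-(4-phenylbut-1-yn-1-yl)benzene | Cc1c(OC)c(C#CCCc2ccccc2)c(CCc2ccccc2OC)c(OC)c1OC | intermediate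
17 | chlorobis(cyclopentadienyl)[(E)-4-phenyl-1-{2,4,5-trimethoxy-6-[2-(2-methoxyphenyl)ethyl]-3-methylphenyl}but-1-en-2-yl]zirconium (zirconium trans to the aryl group; cyclopentadienyl rings drawn sigma-bonded) | Cl[Zr](C1C=CC=C1)(C1C=CC=C1)/C(CCc1ccccc1)=C/c1c(OC)c(C)c(OC)c(OC)c1CCc1ccccc1OC | intermediate
18 | (E)-1-(2-iodo-4-phenylbut-1-en-1-yl)-2,4,5-trimethoxy-6-[2-(2-methoxyphenyl)ethyl]-3-methylbenzene (iodine trans to the aryl group) | I/C(CCc1ccccc1)=C/c1c(OC)c(C)c(OC)c(OC)c1CCc1ccccc1OC | intermediate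
19 | (4-phenyl-1-{2,4,5-trimethoxy-6-[2-(2-methoxyphenyl)ethyl]-3-methylphenyl}but-1-en-2-yl)lithium (lithium trans to the aryl group) | [Li]/C(CCc1ccccc1)=C/c1c(OC)c(C)c(OC)c(OC)c1CCc1ccccc1OC | intermediate
20 | racemic 4-hydroxy-3-methoxy-2-methyl-4-[(1E)-4-phenyl-1-{2,4,5-trimethoxy-6-[2-(2-methoxyphenyl)ethyl]-3-methylphenyl}but-1-en-2-yl]cyclobut-2-en-1-one | CC1=C(OC)C(O)(/C(CCc2ccccc2)=C/c2c(OC)c(C)c(OC)c(OC)c2CCc2ccccc2OC)C1=O | intermediate
21 | (3Z,5E)-4-hydroxy-3-methoxy-2-methyl-5-(2-phenylethyl)-6-{2,4,5-trimethoxy-6-[2-(2-methoxyphenyl)ethyl]-3-methylphenyl}hexa-1,3,5-trien-1-one | O=C=C(C)/C(OC)=C(O)\C(CCc1ccccc1)=C\c1c(OC)c(C)c(OC)c(OC)c1CCc1ccccc1OC | intermediate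
22 | racemic 4-hydroxy-3-methoxy-2-methyl-5-(2-phenylethyl)-6-{2,4,5-trimethoxy-6-[2-(2-methoxyphenyl)ethyl]-3-methylphenyl}cyclohexa-2,4-dien-1-one | CC1=C(OC)C(O)=C(CCc2ccccc2)C(c2c(OC)c(C)c(OC)c(OC)c2CCc2ccccc2OC)C1=O | intermediate
23 | 3-methoxy-2-methyl-5-(2-phenylethyl)-6-{2,4,5-trimethoxy-6-[2-(2-methoxyphenyl)ethyl]-3-methylphenyl}benzene-1,4-diol | Cc1c(O)c(-c2c(OC)c(C)c(OC)c(OC)c2CCc2ccccc2OC)c(CCc2ccccc2)c(O)c1OC | intermediate
24 | 3-methoxy-2-methyl-5-(2-phenylethyl)-6-{2,4,5-trimethoxy-6-[2-(2-methoxyphenyl)ethyl]-3-methylphenyl}cyclohexa-2,5-diene-1,4-dione | CC1=C(OC)C(=O)C(CCc2ccccc2)=C(c2c(OC)c(C)c(OC)c(OC)c2CCc2ccccc2OC)C1=O | intermediate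
25 | 4,4'-dimethoxy-2-[2-(2-methoxyphenyl)ethyl]-5,5'-dimethyl-2'-(2-phenylethyl)-[1,1'-bi(cyclohexane)]-1,1',4,4'-tetraene-3,3',6,6'-tetrone | CC1=C(OC)C(=O)C(CCc2ccccc2)=C(C2=C(CCc3ccccc3OC)C(=O)C(OC)=C(C)C2=O)C1=O | intermediate
26 | 4,4'-dihydroxy-2-[2-(2-methoxyphenyl)ethyl]-5,5'-dimethyl-2'-(2-phenylethyl)-[1,1'-bi(cyclohexane)]-1,1',4,4'-tetraene-3,3',6,6'-tetrone | COc1ccccc1CCC1=C(C2=C(CCc3ccccc3)C(=O)C(O)=C(C)C2=O)C(=O)C(C)=C(O)C1=O | target

**Step count and risks**

Total step count: 11. Longest linear sequence: 10 steps (from 4 through steps 2–11; step 1 supplies dione 3 for steps 3 and 8).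

Steps most likely to fail:

1. Step 9. With the hexasubstituted aryl group on the closing terminus, the 6π closure may be outrun by capture of the ketene by the neighbouring hydroxyl (lactonisation), or the ring opening may take the wrong rotational sense. Fallback: ring A is made on an unhindered substrate and joined to ring B by cross-coupling. It sets out from 3 and 14. Commercial 2-bromo-4-phenylbut-1-ene (C=C(Br)CCc1ccccc1) is lithiated (t-BuLi, Et2O, −78 °C) to (4-phenylbut-1-en-2-yl)lithium F1, which adds to 3 to give racemic 4-hydroxy-3-methoxy-2-methyl-4-(4-phenylbut-1-en-2-yl)cyclobut-2-en-1-one F2. Thermolysis in p-xylene gives 3-methoxy-2-methyl-5-(2-phenylethyl)benzene-1,4-diol F3, which Ag2O oxidises to 3-methoxy-2-methyl-5-(2-phenylethyl)cyclohexa-2,5-diene-1,4-dione F4. Br2 followed by Et3N gives 2-bromo-5-methoxy-6-methyl-3-(2-phenylethyl)cyclohexa-2,5-diene-1,4-dione F5. Iodide 14 is borylated (bis(pinacolato)diboron, PdCl2(dppf), KOAc, dioxane) to 4,4,5,5-tetramethyl-2-{2,4,5-trimethoxy-6-[2-(2-methoxyphenyl)ethyl]-3-methylphenyl}-1,3,2-dioxaborolane F6. Suzuki–Miyaura coupling of F5 with F6 (Pd2(dba)3, SPhos, K3PO4, toluene/H2O) should give 24, where the route is rejoined; step 10 then only has to oxidise ring B.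

2. Step 7. The Zr–H bond may add to the hindered alkyne with the wrong orientation, or too slowly. Fallback: regio- and stereochemistry are fixed by constitution instead of by a hydrometalation. It sets out from 14 and 15. Anti addition of IBr to 15 (CH2Cl2, −78 to 0 °C, iodine at the terminus) gives (E)-2-bromo-1-iodo-4-phenylbut-1-ene F7. Zinc insertion into 14 (Zn dust, LiCl, THF, 50 °C) gives {2,4,5-trimethoxy-6-[2-(2-methoxyphenyl)ethyl]-3-methylphenyl}zinc iodide F8. Negishi coupling at the carbon–iodine bond of F7 (Pd(PPh3)4, THF, rt), with retention, should give (E)-1-(2-bromo-4-phenylbut-1-en-1-yl)-2,4,5-trimethoxy-6-[2-(2-methoxyphenyl)ethyl]-3-methylbenzene F9, bromine trans to the aryl group. Bromine–lithium exchange (t-BuLi, −78 °C) gives vinyllithium 19, and the route is rejoined at 20 under the conditions of step 8.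

3. Step 10. Oxidation of the hindered trimethoxy ring may take an unwanted course (ortho-quinone formation, nitration or benzylic oxidation) instead of clean para oxidative demethylation. Fallback: the quinones are unveiled electrochemically through quinone bisketals. It sets out from 23. Methylation (Me2SO4, K2CO3, acetone) gives 2,3',4,4',5,6'-hexamethoxy-2'-[2-(2-methoxyphenyl)ethyl]-3,5'-dimethyl-6-(2-phenylethyl)-1,1'-biphenyl F10. Anodic oxidation (Pt anode, KOH/MeOH, divided cell, 0 °C) gives the bis(quinone bis(dimethyl ketal)) 3,3,3',3',4,4',6,6,6',6'-decamethoxy-2-[2-(2-methoxyphenyl)ethyl]-5,5'-dimethyl-2'-(2-phenylethyl)-[1,1'-bi(cyclohexane)]-1,1',4,4'-tetraene F11. Mild hydrolysis (aq. AcOH, rt) of the four ketals should give 25, where the route is rejoined.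

Further compounds
F1 | step 9 | (4-phenylbut-1-en-2-yl)lithium | [Li]C(=C)CCc1ccccc1
F2 | step 9 | racemic 4-hydroxy-3-methoxy-2-methyl-4-(4-phenylbut-1-en-2-yl)cyclobut-2-en-1-one | C=C(CCc1ccccc1)C1(O)C(OC)=C(C)C1=O
F3 | step 9 | 3-methoxy-2-methyl-5-(2-phenylethyl)benzene-1,4-diol | Cc1c(O)cc(CCc2ccccc2)c(O)c1OC
F4 | step 9 | 3-methoxy-2-methyl-5-(2-phenylethyl)cyclohexa-2,5-diene-1,4-dione | CC1=C(OC)C(=O)C(CCc2ccccc2)=CC1=O
F5 | step 9 | 2-bromo-5-methoxy-6-methyl-3-(2-phenylethyl)cyclohexa-2,5-diene-1,4-dione | CC1=C(OC)C(=O)C(CCc2ccccc2)=C(Br)C1=O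
F6 | step 9 | 4,4,5,5-tetramethyl-2-{2,4,5-trimethoxy-6-[2-(2-methoxyphenyl)ethyl]-3-methylphenyl}-1,3,2-dioxaborolane | Cc1c(OC)c(B2OC(C)(C)C(C)(C)O2)c(CCc2ccccc2OC)c(OC)c1OC
F7 | step 7 | (E)-2-bromo-1-iodo-4-phenylbut-1-ene | I/C=C(/Br)CCc1ccccc1
F8 | step 7 | {2,4,5-trimethoxy-6-[2-(2-methoxyphenyl)ethyl]-3-methylphenyl}zinc iodide | Cc1c(OC)c([Zn]I)c(CCc2ccccc2OC)c(OC)c1OC
F9 | step 7 | (E)-1-(2-bromo-4-phenylbut-1-en-1-yl)-2,4,5-trimethoxy-6-[2-(2-methoxyphenyl)ethyl]-3-methylbenzene | Br/C(CCc1ccccc1)=C/c1c(OC)c(C)c(OC)c(OC)c1CCc1ccccc1OC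
F10 | step 10 | 2,3',4,4',5,6'-hexamethoxy-2'-[2-(2-methoxyphenyl)ethyl]-3,5'-dimethyl-6-(2-phenylethyl)-1,1'-biphenyl | Cc1c(OC)c(-c2c(OC)c(C)c(OC)c(OC)c2CCc2ccccc2OC)c(CCc2ccccc2)c(OC)c1OC
F11 | step 10 | 3,3,3',3',4,4',6,6,6',6'-decamethoxy-2-[2-(2-methoxyphenyl)ethyl]-5,5'-dimethyl-2'-(2-phenylethyl)-[1,1'-bi(cyclohexane)]-1,1',4,4'-tetraene | CC1=C(OC)C(OC)(OC)C(CCc2ccccc2)=C(C2=C(CCc3ccccc3OC)C(OC)(OC)C(OC)=C(C)C2(OC)OC)C1(OC)OC
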